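**Retrosynthetic overview**

1. The target is traced back to cis-decalin-2,8-dione 12, which already carries the full C9 side chain. The forward moves are C2–O angeloylation, thermodynamic reduction of the C2 ketone, and conversion of C8=O into C8(CH3)=C7 via enol triflate and Negishi methylation.
2. 12 comes from ring enlargement of the cis-hydrindanone 10. The enabling feature is the exocyclic C8=C9 alkylidene on the five-membered ring C5–C6–C7–C8–C10, next to quaternary C10. Its bromohydrin (tertiary C8–OH, C9–Br) lets the C8–C10 bond shift to C9, so C9 is inserted and the cyclopentane becomes six-membered ring B with the C8 ketone.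
3. 10 comes from Pd–H reductive 5-exo cyclisation of alkynyl enone 9, which forms C8–C10 and sets C10 cis to H-5 through the tether.
4. 9 comes from allylic oxidation of enyne 8, which is assembled by sp–sp3 coupling of alkyne 4 (from (R)-α-ionone: ring A and C5) with iodide 7 (from methyl hydrogen (R)-3-methylglutarate: C13).
5. Ring order: ring A is bought; the five-membered precursor of ring B is closed in step 7; ring B is formed by 5 → 6 enlargement in step 8.

Key step: step 8

Remark: the target SMILES is read as the 2S,5R,9R,10S,13R isomer (cis ring fusion; C9 chain and C2 angelate both anti to CH3-10). (R)-α-Ionone, methyl hydrogen (R)-3-methylglutarate and angelic anhydride are assumed to be purchasable in the stated isomeric form. Labdane numbering (C1–C20) is used for positions throughout.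

**Route**

Step 1
Reactants: 1 (R)-α-ionone
Product: 2 4-[(1R)-2,6,6-trimethylcyclohex-2-en-1-yl]butan-2-one
Conditions: Bu3SnH, Pd(PPh3)4 (2 mol%), AcOH, THF, rt
Reagents that add atoms: none
Why: Pd-catalysed conjugate reduction with tin hydride (Keinan type) should saturate only the enone C=C and leave the trisubstituted ring alkene and the ring stereocentre (future C5) untouched.

Step 2
Reactants: 2 4-[(1R)-2,6,6-trimethylcyclohex-2-en-1-yl]butan-2-one
Product: 4 (6R)-6-(but-3-yn-1-yl)-1,5,5-trimethylcyclohex-1-ene, via enol phosphate 3 (not isolated)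
Conditions: LDA (1.1 equiv), THF, −78 °C; ClP(O)(OEt)2, −78 °C to rt; LDA (2.3 equiv), −78 °C to rt; H2O
Reagents that add atoms: diethyl chlorophosphate CCOP(=O)(Cl)OCC (its atoms stay only in 3)
Why: Negishi's methyl ketone to terminal alkyne sequence (kinetic enolate on the CH3 side, enol phosphate, double elimination) should turn C8(=O)–C9H3 into C8≡C9H without touching the ring stereocentre.

Step 3
Reactants: 5 methyl hydrogen (R)-3-methylglutarate
Product: 6 methyl (3R)-5-hydroxy-3-methylpentanoate
Conditions: BH3·SMe2, THF, −10 °C to rt; MeOH quench; used crude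
Reagents that add atoms: none
Why: borane reduces the free carboxylic acid much faster than the methyl ester, the β-stereocentre (future C13) is not enolisable, and immediate use forestalls lactonisation.

Step 4
Reactants: 6 methyl (3R)-5-hydroxy-3-methylpentanoate
Product: 7 methyl (3S)-5-iodo-3-methylpentanoate
Conditions: I2, PPh3, imidazole, CH2Cl2, 0 °C
Reagents that add atoms: iodine II
Why: Appel-type (Garegg–Samuelsson) iodination of the primary alcohol runs under neutral conditions that leave the ester and the stereocentre alone (the descriptor changes only through CIP priorities).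

Step 5
Reactants: 4 (6R)-6-(but-3-yn-1-yl)-1,5,5-trimethylcyclohex-1-ene; 7 methyl (3S)-5-iodo-3-methylpentanoate
Product: 8 methyl (3R)-3-methyl-9-[(1R)-2,6,6-trimethylcyclohex-2-en-1-yl]non-6-ynoate
Conditions: [(π-allyl)PdCl]2 (2.5 mol%), 1,3-di(1-adamantyl)imidazolium chloride (5 mol%), CuI (7.5 mol%), Cs2CO3, DMF–Et2O (1:2), 45 °C
Reagents that add atoms: none
Why: Pd/NHC–Cu Sonogashira coupling of a terminal alkyne with an unactivated primary alkyl iodide should form the C9–C11 bond without a strong base, so the methyl ester survives and no stereocentre is touched.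

Step 6
Reactants: 8 methyl (3R)-3-methyl-9-[(1R)-2,6,6-trimethylcyclohex-2-en-1-yl]non-6-ynoate
Product: 9 methyl (3R)-3-methyl-9-[(1R)-2,6,6-trimethyl-4-oxocyclohex-2-en-1-yl]non-6-ynoate
Conditions: CrO3, 3,5-dimethylpyrazole, CH2Cl2, −20 °C
Reagents that add atoms: chromium trioxide O=[Cr](=O)=O
Why: Cr(VI)–pyrazole allylic oxidation should convert the unhindered ring allylic methylene C2 into the enone, as in the oxidation of α-ionone to 3-oxo-α-ionone; the tertiary C5–H and the less activated propargylic methylenes react more slowly, and the non-basic medium keeps the γ-stereocentre C5 intact.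

Step 7
Reactants: 9 methyl (3R)-3-methyl-9-[(1R)-2,6,6-trimethyl-4-oxocyclohex-2-en-1-yl]non-6-ynoate
Product: 10 methyl (3R,6E)-3-methyl-6-[(3aR,7aS)-4,4,7a-trimethyl-6-oxooctahydro-1H-inden-1-ylidene]hexanoate
Conditions: Pd2(dba)3·CHCl3 (2.5 mol%), P(o-tol)3 (10 mol%), AcOH, Et3SiH, toluene, 40 °C
Reagents that add atoms: none
Why: In this Trost-type Pd–H reductive enyne cyclisation, syn hydropalladation of the alkyne (Pd on C8), 5-exo insertion of the enone at C10 and protonolysis/hydride turnover of the Pd enolate should give the E-alkylidene cis-hydrindanone (H on C9 cis to C10); the three-atom tether from C5 can reach only its own face of C10, so CH3-10 ends cis to H-5.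

Step 8
Reactants: 10 methyl (3R,6E)-3-methyl-6-[(3aR,7aS)-4,4,7a-trimethyl-6-oxooctahydro-1H-inden-1-ylidene]hexanoate
Product: 12 methyl (3R)-3-methyl-5-[(1S,4aR,8aS)-5,5,8a-trimethyl-2,7-dioxodecahydronaphthalen-1-yl]pentanoate, via bromohydrin 11 (not isolated)
Conditions: NBS, NaHCO3, THF–H2O (3:1), 0 °C; crude 11, then AgBF4, 2,6-di-tert-butylpyridine, CH2Cl2, −40 to 0 °C
Reagents that add atoms: water O; N-bromosuccinimide O=C1CCC(=O)N1Br (bromine stays only in 11)
Why: NBS should deliver Br+ to the exocyclic C8=C9 alkene on the convex face of the cis-hydrindane (anti to ring A) and water should open the bromonium at the tertiary ring carbon C8, so that 11 carries C8–OH next to C9–Br; Ag+ then removes bromide while the antiperiplanar C8–C10 bond shifts to C9 and the carbinol collapses to the C8 ketone. The closest known reaction type is the Tiffeneau–Demjanov/Sisti ring enlargement of 1-(1-haloalkyl)cycloalkanols (silver-assisted semipinacol shift), which turns cyclopentanols into 2-alkylcyclohexanones. No ring is closed by an exo or endo cyclisation: ring B arises because C9 is inserted between C8 and C10 of the five-membered ring C5–C6–C7–C8–C10 (5 → 6). C9 is set by inversion at the carbon that loses bromide (anti bromohydrin of the E alkene), C10 migrates with retention, and C5 is untouched. The step needs C10 rather than C7 to migrate: in the rotamer that keeps the C9 hydrogen between the two ring carbons, C9–Br is antiperiplanar to C8–C10, and quaternary C10 is also the electronically better migrating group; the hindered pyridine traps HBF4 so that the new α-stereocentre C9 should not epimerise.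

Step 9
Reactants: 12 methyl (3R)-3-methyl-5-[(1S,4aR,8aS)-5,5,8a-trimethyl-2,7-dioxodecahydronaphthalen-1-yl]pentanoate
Product: 13 methyl (3R)-3-methyl-5-[(1S,4aR,8aS)-5,5,8a-trimethyl-7-oxo-2-(trifluoromethylsulfonyloxy)-1,4,4a,5,6,7,8,8a-octahydronaphthalen-1-yl]pentanoate
Conditions: KHMDS (1.05 equiv), THF, −78 °C; PhNTf2, −78 to −30 °C
Reagents that add atoms: N-phenylbis(trifluoromethanesulfonimide) O=S(=O)(N(c1ccccc1)S(=O)(=O)C(F)(F)F)C(F)(F)F
Why: kinetic deprotonation should occur at the unhindered C7 methylene (axial H on the convex face) rather than at tertiary C9 or at the neopentylic C1/C3 methylenes flanking the C2 ketone, giving the Δ7 enol triflate and leaving C9 untouched.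

Step 10
Reactants: 13 methyl (3R)-3-methyl-5-[(1S,4aR,8aS)-5,5,8a-trimethyl-7-oxo-2-(trifluoromethylsulfonyloxy)-1,4,4a,5,6,7,8,8a-octahydronaphthalen-1-yl]pentanoate
Product: 14 methyl (3R)-3-methyl-5-[(1R,4aR,8aS)-2,5,5,8a-tetramethyl-7-oxo-1,4,4a,5,6,7,8,8a-octahydronaphthalen-1-yl]pentanoate
Conditions: Me2Zn, Pd(PPh3)4 (5 mol%), THF, 0 °C to rt
Reagents that add atoms: dimethylzinc C[Zn]C
Why: Negishi coupling of the enol triflate should install the C8 methyl with the C7=C8 alkene fixed in place, since dimethylzinc does not add to the hindered C2 ketone or the ester.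

Step 11
Reactants: 14 methyl (3R)-3-methyl-5-[(1R,4aR,8aS)-2,5,5,8a-tetramethyl-7-oxo-1,4,4a,5,6,7,8,8a-octahydronaphthalen-1-yl]pentanoate
Product: 15 (3R)-3-methyl-5-[(1R,4aR,8aS)-2,5,5,8a-tetramethyl-7-oxo-1,4,4a,5,6,7,8,8a-octahydronaphthalen-1-yl]pentanoic acid
Conditions: LiOH, THF–H2O, rt; 1 M HCl
Reagents that add atoms: lithium hydroxide [Li+].[OH-]
Why: saponification unmasks the carboxylate, which is inert in the dissolving-metal step that follows, and no stereocentre sits α to a carbonyl group.

Step 12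
Reactants: 15 (3R)-3-methyl-5-[(1R,4aR,8aS)-2,5,5,8a-tetramethyl-7-oxo-1,4,4a,5,6,7,8,8a-octahydronaphthalen-1-yl]pentanoic acid
Product: 16 (3R)-5-[(1R,4aR,7S,8aS)-7-hydroxy-2,5,5,8a-tetramethyl-1,4,4a,5,6,7,8,8a-octahydronaphthalen-1-yl]-3-methylpentanoic acid
Conditions: Li, NH3(l)–THF, t-BuOH, −78 °C; NH4Cl
Reagents that add atoms: none
Why: dissolving-metal reduction of the hindered C2 ketone should give the thermodynamically favoured equatorial alcohol (2α-OH, hydrogen placed axially between the syn-axial C4 and C10 methyls), which is the target configuration, while the isolated C7=C8 alkene and the carboxylate are not reduced.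

Step 13
Reactants: 16 (3R)-5-[(1R,4aR,7S,8aS)-7-hydroxy-2,5,5,8a-tetramethyl-1,4,4a,5,6,7,8,8a-octahydronaphthalen-1-yl]-3-methylpentanoic acid; 17 angelic anhydride
Product: 18 (3R)-3-methyl-5-[(1R,4aR,7S,8aS)-2,5,5,8a-tetramethyl-7-{[(2Z)-2-methylbut-2-enoyl]oxy}-1,4,4a,5,6,7,8,8a-octahydronaphthalen-1-yl]pentanoic acid (target)
Conditions: LiHMDS (2.1 equiv), THF, −78 °C; 17 (1.2 equiv), −78 to 0 °C; aq. NaHCO3, then 1 M HCl
Reagents that add atoms: none
Why: the lithium alkoxide of the unhindered equatorial C2–OH should be acylated by the anhydride much faster than the lithium carboxylate; low-temperature alkoxide acylation avoids the amine- or phosphine-induced Z to E isomerisation of angelates, and any mixed anhydride at C15 is hydrolysed in the bicarbonate work-up.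

**Compound list**

1 | (R)-α-ionone, (3E)-4-[(1R)-2,6,6-trimethylcyclohex-2-en-1-yl]but-3-en-2-one | CC1=CCCC(C)(C)[C@H]1/C=C/C(C)=O | starting material
2 | 4-[(1R)-2,6,6-trimethylcyclohex-2-en-1-yl]butan-2-one | CC1=CCCC(C)(C)[C@H]1CCC(C)=O | intermediate
3 | diethyl 4-[(1R)-2,6,6-trimethylcyclohex-2-en-1-yl]but-1-en-2-yl phosphate | CC1=CCCC(C)(C)[C@H]1CCC(=C)OP(=O)(OCC)OCC | intermediate
4 | (6R)-6-(but-3-yn-1-yl)-1,5,5-trimethylcyclohex-1-ene | CC1=CCCC(C)(C)[C@H]1CCC#C | intermediate
5 | methyl hydrogen (R)-3-methylglutarate, (3R)-5-methoxy-3-methyl-5-oxopentanoic acid | OC(=O)C[C@@H](C)CC(=O)OC | starting material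
6 | methyl (3R)-5-hydroxy-3-methylpentanoate | OCC[C@@H](C)CC(=O)OC | intermediate
7 | methyl (3S)-5-iodo-3-methylpentanoate | ICC[C@@H](C)CC(=O)OC | intermediate
8 | methyl (3R)-3-methyl-9-[(1R)-2,6,6-trimethylcyclohex-2-en-1-yl]non-6-ynoate | CC1=CCCC(C)(C)[C@H]1CCC#CCC[C@@H](C)CC(=O)OC | intermediate
9 | methyl (3R)-3-methyl-9-[(1R)-2,6,6-trimethyl-4-oxocyclohex-2-en-1-yl]non-6-ynoate | CC1=CC(=O)CC(C)(C)[C@H]1CCC#CCC[C@@H](C)CC(=O)OC | intermediate
10 | methyl (3R,6E)-3-methyl-6-[(3aR,7aS)-4,4,7a-trimethyl-6-oxooctahydro-1H-inden-1-ylidene]hexanoate | O=C1CC(C)(C)[C@H]2CC/C(=C\CC[C@@H](C)CC(=O)OC)[C@@]2(C)C1 | intermediate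
11 | methyl (3R,6S)-6-bromo-6-[(1R,3aR,7aS)-1-hydroxy-4,4,7a-trimethyl-6-oxooctahydro-1H-inden-1-yl]-3-methylhexanoate | O=C1CC(C)(C)[C@H]2CC[C@](O)([C@@H](Br)CC[C@@H](C)CC(=O)OC)[C@@]2(C)C1 | intermediate
12 | methyl (3R)-3-methyl-5-[(1S,4aR,8aS)-5,5,8a-trimethyl-2,7-dioxodecahydronaphthalen-1-yl]pentanoate | O=C1CC(C)(C)[C@H]2CCC(=O)[C@@H](CC[C@@H](C)CC(=O)OC)[C@@]2(C)C1 | intermediate
13 | methyl (3R)-3-methyl-5-[(1S,4aR,8aS)-5,5,8a-trimethyl-7-oxo-2-(trifluoromethylsulfonyloxy)-1,4,4a,5,6,7,8,8a-octahydronaphthalen-1-yl]pentanoate | O=C1CC(C)(C)[C@H]2CC=C(OS(=O)(=O)C(F)(F)F)[C@@H](CC[C@@H](C)CC(=O)OC)[C@@]2(C)C1 | intermediate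
14 | methyl (3R)-3-methyl-5-[(1R,4aR,8aS)-2,5,5,8a-tetramethyl-7-oxo-1,4,4a,5,6,7,8,8a-octahydronaphthalen-1-yl]pentanoate | O=C1CC(C)(C)[C@H]2CC=C(C)[C@@H](CC[C@@H](C)CC(=O)OC)[C@@]2(C)C1 | intermediate
15 | (3R)-3-methyl-5-[(1R,4aR,8aS)-2,5,5,8a-tetramethyl-7-oxo-1,4,4a,5,6,7,8,8a-octahydronaphthalen-1-yl]pentanoic acid | O=C1CC(C)(C)[C@H]2CC=C(C)[C@@H](CC[C@@H](C)CC(=O)O)[C@@]2(C)C1 | intermediate
16 | (3R)-5-[(1R,4aR,7S,8aS)-7-hydroxy-2,5,5,8a-tetramethyl-1,4,4a,5,6,7,8,8a-octahydronaphthalen-1-yl]-3-methylpentanoic acid | O[C@H]1CC(C)(C)[C@H]2CC=C(C)[C@@H](CC[C@@H](C)CC(=O)O)[C@@]2(C)C1 | intermediate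
17 | angelic anhydride, (2Z)-2-methylbut-2-enoic anhydride | C/C=C(/C)C(=O)OC(=O)C(\C)=C/C | starting material
18 | (3R)-3-methyl-5-[(1R,4aR,7S,8aS)-2,5,5,8a-tetramethyl-7-{[(2Z)-2-methylbut-2-enoyl]oxy}-1,4,4a,5,6,7,8,8a-octahydronaphthalen-1-yl]pentanoic acid | C/C=C(/C)C(=O)O[C@H]1CC(C)(C)[C@H]2CC=C(C)[C@@H](CC[C@@H](C)CC(=O)O)[C@@]2(C)C1 | target

**Step count**

Total: 13 steps. Longest linear sequence: 11 steps (steps 1, 2, 5 to 13 from (R)-α-ionone); steps 3 and 4 form the side-chain branch.

**Steps most likely to fail**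

Step 8. The bromonium may form on the concave face, which after the shift would give the C9 epimer. The silver-promoted ionisation may also end in epoxide closure, hydride shift or C7 migration instead of the ring-enlarging shift. The fallback sets out from 10. Buffered mCPBA should epoxidise the alkene irreversibly on the convex face to the spiro-epoxide F1. Aqueous HClO4 in THF should open it at the tertiary C8 with inversion to the anti-diol F2. Selective mesylation of the secondary C9–OH (MsCl, Et3N, −20 °C) gives the mesylate F3. Et2AlCl in CH2Cl2 at −78 °C then brings about the chelation-controlled Tsuchihashi–Suzuki 1,2-shift of C10 to C9 and comes back to the route at 12. In this variant the face is fixed by a sterically controlled epoxidation and the shift is driven by an aluminium alkoxide instead of a silver-assisted ionisation.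

Step 7. The Pd–H/silane system may simply reduce the enone, or hydropalladation may take the reverse regiochemistry so that the alkenyl–Pd cannot insert at the fully substituted C10. The fallback sets out from 4. Allylic oxidation (CrO3, 3,5-dimethylpyrazole) gives the terminal-alkyne enone F4. With Bu3SnH/AIBN in benzene at 80 °C, the stannyl radical adds to the terminal alkyne carbon and the vinyl radical closes 5-exo on C10 to the cis-fused E-vinylstannane F5. Iododestannylation (I2, CH2Cl2, 0 °C) gives the vinyl iodide F6. Negishi coupling with the alkylzinc iodide F7 (from 7 with Zn dust and LiCl in THF) under Pd(dppf)Cl2 catalysis comes back to the route at 10.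

Step 9. Site selectivity of the enolisation may be lost (C1/C3 next to the C2 ketone, or C9 with epimerisation), giving mixed enol triflates. The fallback sets out from 10. The C2 ketone, the only carbonyl group at that stage, is masked as the dioxolane F8 (1,2-bis(trimethylsilyloxy)ethane, cat. TMSOTf, CH2Cl2, −78 to −20 °C). Under the conditions of steps 8 to 10, F8 is taken through the ketal bromohydrin F9 and the silver-promoted shift to the mono-ketone F10, then to the enol triflate F11 and the methylated ketal F12. PPTS in wet acetone then comes back to the route at 14.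

Further compounds
F1 | step 8 | convex-face spiro-epoxide of 10 (oxirane across C8–C9, oxygen syn to the angular methyl) | O=C1CC(C)(C)[C@H]2CC[C@]3(O[C@H]3CC[C@@H](C)CC(=O)OC)[C@@]2(C)C1
F2 | step 8 | anti-diol of 10 (tertiary C8–OH anti to the angular methyl, secondary C9–OH) | O=C1CC(C)(C)[C@H]2CC[C@](O)([C@@H](O)CC[C@@H](C)CC(=O)OC)[C@@]2(C)C1
F3 | step 8 | C9 methanesulfonate of diol F2 | O=C1CC(C)(C)[C@H]2CC[C@](O)([C@@H](OS(C)(=O)=O)CC[C@@H](C)CC(=O)OC)[C@@]2(C)C1
F4 | step 7 | (4R)-4-(but-3-yn-1-yl)-3,5,5-trimethylcyclohex-2-en-1-one | CC1=CC(=O)CC(C)(C)[C@H]1CCC#C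
F5 | step 7 | (3E,3aS,7aR)-3a,7,7-trimethyl-3-[(tributylstannyl)methylidene]octahydro-5H-inden-5-one | O=C1CC(C)(C)[C@H]2CC/C(=C\[Sn](CCCC)(CCCC)CCCC)[C@@]2(C)C1
F6 | step 7 | (3E,3aS,7aR)-3-(iodomethylidene)-3a,7,7-trimethyloctahydro-5H-inden-5-one | O=C1CC(C)(C)[C@H]2CC/C(=C\I)[C@@]2(C)C1
F7 | step 7 | [(3S)-5-methoxy-3-methyl-5-oxopentyl]zinc iodide | I[Zn]CC[C@@H](C)CC(=O)OC
F8 | step 9 | C2 ethylene ketal of 10 | C13(OCCO3)CC(C)(C)[C@H]2CC/C(=C\CC[C@@H](C)CC(=O)OC)[C@@]2(C)C1
F9 | step 9 | C2 ethylene ketal of bromohydrin 11 | C13(OCCO3)CC(C)(C)[C@H]2CC[C@](O)([C@@H](Br)CC[C@@H](C)CC(=O)OC)[C@@]2(C)C1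
F10 | step 9 | C2 ethylene ketal of 12 (C8 ketone free) | C13(OCCO3)CC(C)(C)[C@H]2CCC(=O)[C@@H](CC[C@@H](C)CC(=O)OC)[C@@]2(C)C1
F11 | step 9 | C2 ethylene ketal of enol triflate 13 | C13(OCCO3)CC(C)(C)[C@H]2CC=C(OS(=O)(=O)C(F)(F)F)[C@@H](CC[C@@H](C)CC(=O)OC)[C@@]2(C)C1
F12 | step 9 | C2 ethylene ketal of 14 | C13(OCCO3)CC(C)(C)[C@H]2CC=C(C)[C@@H](CC[C@@H](C)CC(=O)OC)[C@@]2(C)C1
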